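The synthesis rests on reading C1 (carbonyl), C2 (ethyl branch) and C3 (hydroxyl), a 2,3-syn aldol triad, as a cis-3,4-disubstituted oxetan-2-one ring (O3–C1–C2–C3). That ring equals the trans C2–C3 oxirane plus carbon monoxide. One catalytic carbonylation forms C1–C2 and C1–O3, closes the four-membered ring, sets C2 by inversion, and masks acid and alcohol together. The precursor is the fully protected C2–C16 polyol (2R,3R)-epoxide. It is assembled by a three-component dithiane relay coupling of two terminal epoxides, followed by a Shi epoxidation. Once the C16–C17 vinyl iodide is in place the lactone is hydrolysed. Esterification and a ring-closing Stille coupling then build the 28-membered ring.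

Key step: step 15

Remarks on the chemistry
- **Numbering:** macrolide numbering is used throughout. C1 is the lactone carbonyl, C27 the ester carbinol carbon and C28 its methyl.
- **Target configuration:** 2S,3R,5S,9S,11S,13R,14R,15R,26R,27R with an all-E C16–C25 pentaene. The relative relationships are 2,3-syn, 3,5-anti, 9,11-syn, 11,13-anti, 13,14-anti, 14,15-syn and 26,27-syn.
- **Descriptors:** those at C11, C13 and C15 differ in some intermediates only because substituent priorities change. The spatial arrangement is always that of the target.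
- **Design of the carbonylation substrate, O5:** O5 carries TIPS. This is the oxygen on the arm that must screen C3, and TIPS also resists migration to O3 later.
- **Design of the carbonylation substrate, O16:** O16 is a benzyl ether. It is inert to dioxirane and cobaltate and is removable by hydrogenolysis once no alkene remains.
- **Assumption:** compounds 1, 4, 9, 15, 26, 34 and 39, (−)-Ipc2BOMe and the Shi ketone are taken as purchasable. The carbonylation catalyst is made beforehand from its ligand, Et2AlCl and NaCo(CO)4.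
- **Abbreviations:** TBS = tert-butyldimethylsilyl, TIPS = triisopropylsilyl, TES = triethylsilyl, Bn = benzyl, Ipc = isopinocampheyl.

**East epoxide (C2–C10)**

Step 1
Reactants: 1 hepta-1,6-diene
Product: 2 1,2:6,7-diepoxyheptane (all stereoisomers)
Conditions: mCPBA (2.3 equiv), CH2Cl2, 0 °C to rt
Reagents that add atoms: mCPBA, O=C(OO)c1cccc(Cl)c1
Why: Prilezhaev epoxidation of two isolated terminal alkenes is routine, and no stereocontrol is needed because step 2 sorts the isomers.

Step 2
Reactants: 2 1,2:6,7-diepoxyheptane (all stereoisomers)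
Product: 3 (2S,6S)-1,2:6,7-diepoxyheptane
Conditions: (S,S)-(salen)Co(OAc) (1 mol%), H2O (1.1 equiv), THF, 0 °C to rt; distillation
Reagents that add atoms: none
Why: Jacobsen hydrolytic kinetic resolution: the (S,S)-cobalt catalyst hydrolyses (R)-configured terminal oxiranes much faster, so only the isomer with two (S)-rings stays intact, which fixes C5 and C9 and sharpens the optical purity by double selection.

Step 3
Reactants: 4 but-1-yne; 3 (2S,6S)-1,2:6,7-diepoxyheptane (3 equiv, excess recovered)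
Product: 7 (3E,6S)-9-[(2S)-oxiran-2-yl]non-3-en-6-ol, via alkenylalane 5 (not isolated), via lithium alanate 6 (not isolated)
Conditions: 4, i-Bu2AlH, hexane, sealed vessel, 50 °C; n-BuLi, THF, −40 °C; added to 3, THF, −40 to 0 °C; aq. potassium sodium tartrate
Reagents that add atoms: none
Why: syn-Hydroalumination fixes the (E)-geometry of C2=C3 and the derived alkenyl alanate opens a terminal oxirane at its CH2 carbon (SN2 epoxide opening, C5–O untouched); the two rings of C2-symmetric 3 are homotopic, so mono-opening gives one compound and the excess of 3 curbs double opening.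

Step 4
Reactants: 7 (3E,6S)-9-[(2S)-oxiran-2-yl]non-3-en-6-ol
Product: 8 east epoxide, the O5-TIPS ether of 7
Conditions: TIPSOTf, 2,6-lutidine, CH2Cl2, −78 to −20 °C
Reagents that add atoms: TIPSOTf, CC(C)[Si](OS(=O)(=O)C(F)(F)F)(C(C)C)C(C)C
Why: Silyl triflate protection buffered by a hindered base leaves the oxirane alone, and TIPS is chosen because this group must screen C3 in step 15 and resist O5-to-O3 migration in step 19.

**West epoxide (C12–C16)**

Step 5
Reactants: 9 benzyloxyacetaldehyde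
Product: 11 (2S,3R)-1-(benzyloxy)-3-methylpent-4-en-2-ol, via borinate 10 (not isolated)
Conditions: cis-but-2-ene, n-BuLi, KOt-Bu, THF, −78 to −45 °C; (−)-Ipc2BOMe, −78 °C; BF3·OEt2; 9, −78 °C; then NaOH, H2O2, 0 °C to rt
Reagents that add atoms: cis-but-2-ene (transferred as (Z)-crotyl-B(Ipc)2), C/C=C\C
Why: Brown asymmetric (Z)-crotylboration runs through a closed chair transition state that gives the 14,15-syn pair, and the Ipc ligands derived from (+)-α-pinene select the aldehyde face that leads to 15S,14R.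

Step 6
Reactants: 11 (2S,3R)-1-(benzyloxy)-3-methylpent-4-en-2-ol
Product: 12 O15-TBS ether of 11
Conditions: TBSCl, imidazole, DMF, rt
Reagents that add atoms: TBSCl, CC(C)(C)[Si](C)(C)Cl
Why: Routine imidazole-promoted silylation of the secondary alcohol.

Step 7
Reactants: 12 O15-TBS ether of 11
Product: 13 C12–C13 oxirane, both C13 epimers
Conditions: mCPBA, CH2Cl2, 0 °C to rt
Reagents that add atoms: mCPBA, O=C(OO)c1cccc(Cl)c1
Why: Prilezhaev epoxidation of the only alkene; facial control is not required because step 8 selects the C13 epimer.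

Step 8
Reactants: 13 C12–C13 oxirane, both C13 epimers
Product: 14 west epoxide, (2S)-2-[(2R,3S)-4-(benzyloxy)-3-(tert-butyldimethylsilyloxy)butan-2-yl]oxirane
Conditions: (S,S)-(salen)Co(OAc) (2 mol%), H2O (slight excess over the unwanted epimer), THF, rt
Reagents that add atoms: none
Why: Jacobsen hydrolytic kinetic resolution acts here under catalyst control on an epimer pair: the (R)-oxirane is hydrolysed and the (S)-oxirane is left, whose C13–O bond has the orientation of the target (13,14-anti; the descriptor turns to R once C12 is bound to carbon).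

**Linchpin**

Step 9
Reactants: 15 1,3-dithiane
Product: 17 2-(tert-butyldimethylsilyl)-1,3-dithiane, via 2-lithio-1,3-dithiane 16 (not isolated)
Conditions: n-BuLi, THF, −30 °C; TBSCl, −78 °C to rt
Reagents that add atoms: TBSCl, CC(C)(C)[Si](C)(C)Cl
Why: Corey–Seebach lithiation of the dithiane followed by C-silylation is the standard way to this linchpin.

**Union and elaboration to the epoxide**

Step 10
Reactants: 17 2-(tert-butyldimethylsilyl)-1,3-dithiane; 8 east epoxide; 14 west epoxide
Product: 21 C2–C16 dithiane carbinol (5S,9S,13R,14R,15S), via lithiated silyl dithiane 18 (not isolated), via lithium alkoxide 19 (not isolated), via relayed dithiane anion 20 (not isolated)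
Conditions: 17, t-BuLi, Et2O, −78 to −45 °C; 8, Et2O, −78 to −25 °C; 14, THF–HMPA, −78 to 0 °C; H2O
Reagents that add atoms: none
Why: Three-component anion relay (linchpin) coupling: the lithiated silyl dithiane opens 8 at C10, HMPA triggers a 1,4-Brook rearrangement that moves TBS to O9 and regenerates a dithiane anion, and this opens the more hindered 14 at C12; both SN2 openings occur at CH2, so C9 and C13 are not touched.

Step 11
Reactants: 21 C2–C16 dithiane carbinol
Product: 22 C11 ketone with free 13-OH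
Conditions: MeI, CaCO3, MeCN–H2O (9:1), 45 °C
Reagents that add atoms: water, O
Why: Alkylative dithiane hydrolysis (S-methylation, then water) under CaCO3 buffering unmasks the C11 ketone without harming the alkene, the silyl ethers or the β-hydroxy ketone.

Step 12
Reactants: 22 C11 ketone with free 13-OH
Product: 23 11,13-anti diol
Conditions: Me4NBH(OAc)3, MeCN–AcOH (1:1), −30 °C; aq. potassium sodium tartrate
Reagents that add atoms: none
Why: Evans–Saksena reduction: the C13 hydroxyl binds the acetoxyborohydride and hydride is delivered inside a chair transition state, which sets C11 11,13-anti and thereby 9,11-syn.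

Step 13
Reactants: 23 11,13-anti diol
Product: 24 fully protected C2–C16 (E)-alkene (four TBS, one TIPS, one Bn)
Conditions: TBSOTf (3 equiv), 2,6-lutidine, CH2Cl2, −78 to 0 °C
Reagents that add atoms: TBSOTf, CC(C)(C)[Si](C)(C)OS(=O)(=O)C(F)(F)F
Why: Silyl triflate protection caps both hindered secondary alcohols in one operation.

Step 14
Reactants: 24 fully protected C2–C16 (E)-alkene
Product: 25 fully protected C2–C16 (2R,3R)-trans-epoxide
Conditions: D-fructose-derived Shi ketone (30 mol%), KHSO5 (as 2KHSO5·KHSO4·K2SO4), K2CO3, Bu4NHSO4, Na2B4O7/Na2EDTA buffer, MeCN–dimethoxymethane–H2O, 0 °C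
Reagents that add atoms: potassium peroxymonosulfate, [K+].[O-]S(=O)(=O)OO
Why: Shi asymmetric epoxidation: the dioxirane of the D-fructose-derived ketone meets the trans-alkene in a spiro transition state and gives the (2R,3R)-oxirane under catalyst control, the remote stereocentres having little say.

**Key step**

Step 15
Reactants: 25 fully protected C2–C16 (2R,3R)-trans-epoxide; 26 carbon monoxide
Product: 27 fully protected C1–C16 cis-β-lactone (2S,3R)
Conditions: [(L)Al(THF)2][Co(CO)4] (5 mol%; L = N,N'-bis(3-mesityl-5-tert-butylsalicylidene)-1,2-phenylenediaminate), CO (60 bar), THF, 40 °C, autoclave charged under inert gas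
Reagents that add atoms: none
Why: The aluminium cation binds the oxirane oxygen, Co(CO)4− breaks the C2–O bond from the rear (SN2), CO migrates into the new C2–Co bond, and the aluminium alkoxide on C3 attacks the acyl cobalt and sets both ions free again. This is the known ring-expanding carbonylation of trans-2,3-dialkyl oxiranes to cis-β-lactones by [Lewis acid][Co(CO)4] ion pairs, used here on a new substrate. The oxetan-2-one closes in the 4-exo-trig mode. C2 becomes S through the inversion inherent in the SN2 opening of the (2R)-centre fixed in step 14, while C3 keeps its C–O bond and its R configuration, so the trans-oxirane gives the cis-lactone, which is the 2,3-syn pattern. The step needs attack at C2 and not at C3: ethyl is the smaller arm, C3 is screened by the C4–C5 arm with its OTIPS branch and is inductively deactivated by O5, and the 3,3'-dimesityl ligand narrows the pocket so that this difference counts. Silyl and benzyl ethers are poor donors toward the cation and inert to cobaltate, and THF at moderate temperature holds back a second carbonylation and rearrangement to a ketone.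

**From the lactone to the C1–C17 acid**

Step 16
Reactants: 27 fully protected C1–C16 cis-β-lactone
Product: 28 C16 primary alcohol β-lactone
Conditions: H2 (1 atm), Pd/C (10%), EtOAc, rt
Reagents that add atoms: none
Why: Hydrogenolysis of the benzyl ether is safe at this point because no alkene is left, and aliphatic β-lactones and silyl ethers are inert to H2 on palladium.

Step 17
Reactants: 28 C16 primary alcohol β-lactone
Product: 29 C16 aldehyde β-lactone
Conditions: Dess–Martin periodinane, CH2Cl2, 0 °C to rt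
Reagents that add atoms: none
Why: Dess–Martin oxidation is neutral and mild, so the α-silyloxy aldehyde does not epimerise and the β-lactone stays closed.

Step 18
Reactants: 29 C16 aldehyde β-lactone
Product: 30 (16E)-C17 vinyl iodide β-lactone
Conditions: CrCl2 (8 equiv), CHI3 (3 equiv), THF–1,4-dioxane (1:6), 0 °C to rt, dark
Reagents that add atoms: iodoform, IC(I)I
Why: Takai olefination: the geminal dichromium reagent from CHI3 adds to the aldehyde and eliminates to the (E)-vinyl iodide (C17 comes from CHI3), and organochromium reagents do not attack lactones.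

Step 19
Reactants: 30 (16E)-C17 vinyl iodide β-lactone
Product: 31 2,3-syn 3-hydroxy acid
Conditions: LiOH, THF–H2O (4:1), 0 °C; aq. HCl to pH 4
Reagents that add atoms: lithium hydroxide, [Li+].[OH-]
Why: Saponification of the strained lactone by acyl–oxygen cleavage is fast at 0 °C and leaves C2 and C3 unchanged, so the 2,3-syn hydroxy acid is released.

Step 20
Reactants: 31 2,3-syn 3-hydroxy acid
Product: 33 3-OTBS acid, via silyl ester 32 (not isolated)
Conditions: TBSOTf (3 equiv), 2,6-lutidine, CH2Cl2, −78 to 0 °C; then K2CO3, MeOH–THF–H2O, rt; aq. HCl to pH 4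
Reagents that add atoms: TBSOTf, CC(C)(C)[Si](C)(C)OS(=O)(=O)C(F)(F)F
Why: Bis-silylation followed by selective solvolysis of the far more labile silyl ester gives the O3-protected acid, which prevents relactonisation and self-acylation in step 29.

**Stannyl tetraene carbinol (C18–C28)**

Step 21
Reactants: 34 acetaldehyde
Product: 36 (2R,3R)-3-methylpent-4-en-2-ol, via borinate 35 (not isolated)
Conditions: cis-but-2-ene, n-BuLi, KOt-Bu, THF, −78 to −45 °C; (−)-Ipc2BOMe, −78 °C; BF3·OEt2; 34, −78 °C; then NaOH, H2O2, 0 °C to rt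
Reagents that add atoms: cis-but-2-ene (transferred as (Z)-crotyl-B(Ipc)2), C/C=C\C
Why: Brown asymmetric (Z)-crotylboration with the same reagent as in step 5 gives the 26,27-syn pair with 26R,27R through the closed chair transition state.

Step 22
Reactants: 36 (2R,3R)-3-methylpent-4-en-2-ol
Product: 37 O27-TES ether of 36
Conditions: TESCl, imidazole, CH2Cl2, 0 °C to rt
Reagents that add atoms: TESCl, CC[Si](Cl)(CC)CC
Why: Routine imidazole-promoted silylation, which also makes the small alcohol less volatile.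

Step 23
Reactants: 37 O27-TES ether of 36
Product: 38 (2E,4R,5R)-4-methyl-5-(triethylsilyloxy)hex-2-enal
Conditions: crotonaldehyde (5 equiv), second-generation Hoveyda–Grubbs catalyst (5 mol%), CH2Cl2, 40 °C
Reagents that add atoms: crotonaldehyde, C/C=C/C=O
Why: Olefin cross-metathesis of a terminal alkene with an electron-poor enal partner is selective for the (E)-enal and avoids an epimerisable α-methyl aldehyde.

Step 24
Reactants: 39 (E)-pent-2-en-4-yn-1-ol
Product: 40 (2E,4E)-5-(tributylstannyl)penta-2,4-dien-1-ol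
Conditions: Bu3SnH (1.2 equiv), AIBN (cat.), toluene, 85 °C; chromatography on Et3N-washed silica
Reagents that add atoms: tributyltin hydride, CCCC[SnH](CCCC)CCCC
Why: Radical hydrostannation of the terminal alkyne places tin at the terminus, and reversible stannyl radical addition equilibrates the new alkene to the (E)-isomer.

Step 25
Reactants: 40 (2E,4E)-5-(tributylstannyl)penta-2,4-dien-1-ol
Product: 41 [(1E,3E)-5-bromopenta-1,3-dien-1-yl]tributylstannane
Conditions: CBr4, PPh3, CH2Cl2, −20 °C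
Reagents that add atoms: carbon tetrabromide, BrC(Br)(Br)Br
Why: Appel bromination converts the allylic alcohol under neutral conditions that do not protodestannylate the dienylstannane.

Step 26
Reactants: 41 [(1E,3E)-5-bromopenta-1,3-dien-1-yl]tributylstannane
Product: 42 diethyl [(2E,4E)-5-(tributylstannyl)penta-2,4-dien-1-yl]phosphonate
Conditions: P(OEt)3 (neat), 90 °C
Reagents that add atoms: triethyl phosphite, CCOP(OCC)OCC
Why: Michaelis–Arbuzov reaction of the reactive allylic bromide gives the phosphonate without acid or base.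

Step 27
Reactants: 42 diethyl [(2E,4E)-5-(tributylstannyl)penta-2,4-dien-1-yl]phosphonate; 38 (2E,4R,5R)-4-methyl-5-(triethylsilyloxy)hex-2-enal
Product: 44 all-E stannyl tetraene TES ether, via lithiated phosphonate 43 (not isolated)
Conditions: 42, LiN(SiMe3)2, THF, −78 °C; 38, −78 to 0 °C, dark
Reagents that add atoms: none
Why: Horner–Wadsworth–Emmons olefination of an enal with a stabilised dienyl phosphonate anion forms C22=C23 with (E)-preference and gives the all-(E) stannyl tetraene.

Step 28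
Reactants: 44 all-E stannyl tetraene TES ether
Product: 45 (2R,3R,4E,6E,8E,10E)-3-methyl-11-(tributylstannyl)undeca-4,6,8,10-tetraen-2-ol
Conditions: Bu4NF, AcOH (1:1), THF, 0 °C to rt, dark
Reagents that add atoms: none
Why: Buffered fluoride desilylation removes the TES ether, while vinylstannanes, which are sensitive to acid only, survive.

**Endgame**

Step 29
Reactants: 33 3-OTBS acid; 45 stannyl tetraene carbinol
Product: 47 C1–O27 ester carrying the C17 iodide and the C18 stannane, via mixed anhydride 46 (not isolated)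
Conditions: 33, 2,4,6-trichlorobenzoyl chloride, Et3N, toluene, rt; 45, DMAP, toluene, rt, dark
Reagents that add atoms: none
Why: Yamaguchi esterification through the mixed anhydride acylates the hindered C27 alcohol under basic conditions that spare stannane, iodide and silyl ethers, with retention at C27.

Step 30
Reactants: 47 C1–O27 ester carrying the C17 iodide and the C18 stannane
Product: 48 hexa-silylated 28-membered pentaene macrolactone
Conditions: Pd2(dba)3·CHCl3 (20 mol%), AsPh3 (80 mol%), i-Pr2NEt, DMF–THF (1:1), 1 mM, rt, dark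
Reagents that add atoms: none
Why: Intramolecular Stille coupling at high dilution joins C17 and C18 with retention of both alkene geometries, so the pentaene and the 28-membered ring arise together between two unhindered sp2 termini.

Step 31
Reactants: 48 hexa-silylated 28-membered pentaene macrolactone
Product: 49 target macrolide CNP0382847.1
Conditions: HF·pyridine, pyridine, THF, polypropylene vessel, 0 °C to rt, dark
Reagents that add atoms: none
Why: Pyridine-buffered HF cleaves all six silyl ethers (five TBS, one TIPS) by fluoride-driven desilylation without ionising the C15 allylic alcohol or opening the lactone.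

**Compound list**

1 | hepta-1,6-diene | C=CCCCC=C | starting material
2 | 1,2:6,7-diepoxyheptane, all stereoisomers | C1OC1CCCC1CO1 | intermediate
3 | (2S,6S)-1,2:6,7-diepoxyheptane | C1O[C@H]1CCC[C@H]1CO1 | intermediate
4 | but-1-yne | CCC#C | starting material
5 | (E)-but-1-enyl(diisobutyl)alane | CC/C=C/[Al](CC(C)C)CC(C)C | intermediate
6 | lithium (E)-but-1-enyl(butyl)diisobutylalanate | [Li+].CC/C=C/[Al-](CCCC)(CC(C)C)CC(C)C | intermediate
7 | (3E,6S)-9-[(2S)-oxiran-2-yl]non-3-en-6-ol (C2–C10; 5S,9S) | C1O[C@H]1CCC[C@H](O)C/C=C/CC | intermediate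
8 | east epoxide: O5-TIPS ether of 7 (5S,9S) | C1O[C@H]1CCC[C@H](O[Si](C(C)C)(C(C)C)C(C)C)C/C=C/CC | intermediate
9 | benzyloxyacetaldehyde | O=CCOCc1ccccc1 | starting material
10 | bis(isopinocampheyl)borinate of 11 | c1ccccc1COC[C@@H](OB([C@@H]2C[C@@H]3C[C@H]([C@H]2C)C3(C)C)[C@@H]2C[C@@H]3C[C@H]([C@H]2C)C3(C)C)[C@H](C)C=C | intermediate
11 | (2S,3R)-1-(benzyloxy)-3-methylpent-4-en-2-ol (C12–C16; 15S,14R) | c1ccccc1COC[C@@H](O)[C@H](C)C=C | intermediate
12 | O15-TBS ether of 11 | c1ccccc1COC[C@@H](O[Si](C)(C)C(C)(C)C)[C@H](C)C=C | intermediate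
13 | C12–C13 oxirane from 12, both C13 epimers | c1ccccc1COC[C@@H](O[Si](C)(C)C(C)(C)C)[C@H](C)C1CO1 | intermediate
14 | west epoxide: (2S)-2-[(2R,3S)-4-(benzyloxy)-3-(tert-butyldimethylsilyloxy)butan-2-yl]oxirane | c1ccccc1COC[C@@H](O[Si](C)(C)C(C)(C)C)[C@H](C)[C@H]1CO1 | intermediate
15 | 1,3-dithiane | C1CSCSC1 | starting material
16 | 2-lithio-1,3-dithiane | [Li]C1SCCCS1 | intermediate
17 | 2-(tert-butyldimethylsilyl)-1,3-dithiane | CC(C)(C)[Si](C)(C)C1SCCCS1 | intermediate
18 | 2-lithio-2-(tert-butyldimethylsilyl)-1,3-dithiane | [Li]C1([Si](C)(C)C(C)(C)C)SCCCS1 | intermediate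
19 | lithium C9 alkoxide from 18 and 8 (silyl group still on C11) | CC(C)(C)[Si](C)(C)C1(SCCCS1)C[C@@H](O[Li])CCC[C@H](O[Si](C(C)C)(C(C)C)C(C)C)C/C=C/CC | intermediate
20 | C11-lithiated dithiane after the Brook shift (9-OTBS) | [Li]C1(SCCCS1)C[C@@H](O[Si](C)(C)C(C)(C)C)CCC[C@H](O[Si](C(C)C)(C(C)C)C(C)C)C/C=C/CC | intermediate
21 | C2–C16 dithiane carbinol: 2E-alkene, 5-OTIPS, 9-OTBS, C11 as 1,3-dithiane, 13-OH, 14-Me, 15-OTBS, 16-OBn; 5S,9S,13R,14R,15S | c1ccccc1COC[C@@H](O[Si](C)(C)C(C)(C)C)[C@H](C)[C@H](O)CC1(SCCCS1)C[C@@H](O[Si](C)(C)C(C)(C)C)CCC[C@H](O[Si](C(C)C)(C(C)C)C(C)C)C/C=C/CC | intermediate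
22 | C11 ketone, 13-OH free; 5S,9S,13R,14R,15S | c1ccccc1COC[C@@H](O[Si](C)(C)C(C)(C)C)[C@H](C)[C@H](O)CC(=O)C[C@@H](O[Si](C)(C)C(C)(C)C)CCC[C@H](O[Si](C(C)C)(C(C)C)C(C)C)C/C=C/CC | intermediate
23 | 11,13-anti diol; 5S,9S,11R (priority change only),13R,14R,15S | c1ccccc1COC[C@@H](O[Si](C)(C)C(C)(C)C)[C@H](C)[C@H](O)C[C@@H](O)C[C@@H](O[Si](C)(C)C(C)(C)C)CCC[C@H](O[Si](C(C)C)(C(C)C)C(C)C)C/C=C/CC | intermediate
24 | protected C2–C16 (2E)-alkene: 5-OTIPS, 9,11,13,15-tetra-OTBS, 16-OBn; 5S,9S,11S,13R,14R,15S | c1ccccc1COC[C@@H](O[Si](C)(C)C(C)(C)C)[C@H](C)[C@H](O[Si](C)(C)C(C)(C)C)C[C@@H](O[Si](C)(C)C(C)(C)C)C[C@@H](O[Si](C)(C)C(C)(C)C)CCC[C@H](O[Si](C(C)C)(C(C)C)C(C)C)C/C=C/CC | intermediate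
25 | protected C2–C16 trans-epoxide; 2R,3R,5S,9S,11S,13R,14R,15S | c1ccccc1COC[C@@H](O[Si](C)(C)C(C)(C)C)[C@H](C)[C@H](O[Si](C)(C)C(C)(C)C)C[C@@H](O[Si](C)(C)C(C)(C)C)C[C@@H](O[Si](C)(C)C(C)(C)C)CCC[C@H](O[Si](C(C)C)(C(C)C)C(C)C)C[C@H]1O[C@@H]1CC | intermediate
26 | carbon monoxide | [C-]#[O+] | starting material
27 | protected C1–C16 cis-β-lactone; 2S,3R,5S,9S,11S,13R,14R,15S | c1ccccc1COC[C@@H](O[Si](C)(C)C(C)(C)C)[C@H](C)[C@H](O[Si](C)(C)C(C)(C)C)C[C@@H](O[Si](C)(C)C(C)(C)C)C[C@@H](O[Si](C)(C)C(C)(C)C)CCC[C@H](O[Si](C(C)C)(C(C)C)C(C)C)C[C@H]1OC(=O)[C@H]1CC | intermediate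
28 | C16 primary alcohol β-lactone | OC[C@@H](O[Si](C)(C)C(C)(C)C)[C@H](C)[C@H](O[Si](C)(C)C(C)(C)C)C[C@@H](O[Si](C)(C)C(C)(C)C)C[C@@H](O[Si](C)(C)C(C)(C)C)CCC[C@H](O[Si](C(C)C)(C(C)C)C(C)C)C[C@H]1OC(=O)[C@H]1CC | intermediate
29 | C16 aldehyde β-lactone | O=C[C@@H](O[Si](C)(C)C(C)(C)C)[C@H](C)[C@H](O[Si](C)(C)C(C)(C)C)C[C@@H](O[Si](C)(C)C(C)(C)C)C[C@@H](O[Si](C)(C)C(C)(C)C)CCC[C@H](O[Si](C(C)C)(C(C)C)C(C)C)C[C@H]1OC(=O)[C@H]1CC | intermediate
30 | (16E)-17-iodo C1–C17 β-lactone; 15S | I/C=C/[C@@H](O[Si](C)(C)C(C)(C)C)[C@H](C)[C@H](O[Si](C)(C)C(C)(C)C)C[C@@H](O[Si](C)(C)C(C)(C)C)C[C@@H](O[Si](C)(C)C(C)(C)C)CCC[C@H](O[Si](C(C)C)(C(C)C)C(C)C)C[C@H]1OC(=O)[C@H]1CC | intermediate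
31 | (16E)-17-iodo 3-hydroxy acid; 2S,3R | I/C=C/[C@@H](O[Si](C)(C)C(C)(C)C)[C@H](C)[C@H](O[Si](C)(C)C(C)(C)C)C[C@@H](O[Si](C)(C)C(C)(C)C)C[C@@H](O[Si](C)(C)C(C)(C)C)CCC[C@H](O[Si](C(C)C)(C(C)C)C(C)C)C[C@@H](O)[C@H](CC)C(=O)O | intermediate
32 | 3-OTBS acid TBS ester | I/C=C/[C@@H](O[Si](C)(C)C(C)(C)C)[C@H](C)[C@H](O[Si](C)(C)C(C)(C)C)C[C@@H](O[Si](C)(C)C(C)(C)C)C[C@@H](O[Si](C)(C)C(C)(C)C)CCC[C@H](O[Si](C(C)C)(C(C)C)C(C)C)C[C@@H](O[Si](C)(C)C(C)(C)C)[C@H](CC)C(=O)O[Si](C)(C)C(C)(C)C | intermediate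
33 | 3-OTBS acid (C1–C17 fragment) | I/C=C/[C@@H](O[Si](C)(C)C(C)(C)C)[C@H](C)[C@H](O[Si](C)(C)C(C)(C)C)C[C@@H](O[Si](C)(C)C(C)(C)C)C[C@@H](O[Si](C)(C)C(C)(C)C)CCC[C@H](O[Si](C(C)C)(C(C)C)C(C)C)C[C@@H](O[Si](C)(C)C(C)(C)C)[C@H](CC)C(=O)O | intermediate
34 | acetaldehyde | CC=O | starting material
35 | bis(isopinocampheyl)borinate of 36 | C[C@@H](OB([C@@H]1C[C@@H]2C[C@H]([C@H]1C)C2(C)C)[C@@H]1C[C@@H]2C[C@H]([C@H]1C)C2(C)C)[C@H](C)C=C | intermediate
36 | (2R,3R)-3-methylpent-4-en-2-ol (27R,26R) | C[C@@H](O)[C@H](C)C=C | intermediate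
37 | triethyl{[(2R,3R)-3-methylpent-4-en-2-yl]oxy}silane | C[C@@H](O[Si](CC)(CC)CC)[C@H](C)C=C | intermediate
38 | (2E,4R,5R)-4-methyl-5-(triethylsilyloxy)hex-2-enal (C23–C28) | C[C@@H](O[Si](CC)(CC)CC)[C@H](C)/C=C/C=O | intermediate
39 | (E)-pent-2-en-4-yn-1-ol | OC/C=C/C#C | starting material
40 | (2E,4E)-5-(tributylstannyl)penta-2,4-dien-1-ol | OC/C=C/C=C/[Sn](CCCC)(CCCC)CCCC | intermediate
41 | [(1E,3E)-5-bromopenta-1,3-dien-1-yl]tributylstannane | BrC/C=C/C=C/[Sn](CCCC)(CCCC)CCCC | intermediate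
42 | diethyl [(2E,4E)-5-(tributylstannyl)penta-2,4-dien-1-yl]phosphonate (C18–C22) | CCOP(=O)(OCC)C/C=C/C=C/[Sn](CCCC)(CCCC)CCCC | intermediate
43 | C22-lithiated phosphonate 42 | [Li]C(/C=C/C=C/[Sn](CCCC)(CCCC)CCCC)P(=O)(OCC)OCC | intermediate
44 | O27-TES ether of 45 | C[C@@H](O[Si](CC)(CC)CC)[C@H](C)/C=C/C=C/C=C/C=C/[Sn](CCCC)(CCCC)CCCC | intermediate
45 | (2R,3R,4E,6E,8E,10E)-3-methyl-11-(tributylstannyl)undeca-4,6,8,10-tetraen-2-ol (C18–C28) | C[C@@H](O)[C@H](C)/C=C/C=C/C=C/C=C/[Sn](CCCC)(CCCC)CCCC | intermediate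
46 | mixed anhydride of 33 with 2,4,6-trichlorobenzoic acid | I/C=C/[C@@H](O[Si](C)(C)C(C)(C)C)[C@H](C)[C@H](O[Si](C)(C)C(C)(C)C)C[C@@H](O[Si](C)(C)C(C)(C)C)C[C@@H](O[Si](C)(C)C(C)(C)C)CCC[C@H](O[Si](C(C)C)(C(C)C)C(C)C)C[C@@H](O[Si](C)(C)C(C)(C)C)[C@H](CC)C(=O)OC(=O)c1c(Cl)cc(Cl)cc1Cl | intermediate
47 | ester of acid 33 with carbinol 45 (C17 iodide, C18 stannane) | I/C=C/[C@@H](O[Si](C)(C)C(C)(C)C)[C@H](C)[C@H](O[Si](C)(C)C(C)(C)C)C[C@@H](O[Si](C)(C)C(C)(C)C)C[C@@H](O[Si](C)(C)C(C)(C)C)CCC[C@H](O[Si](C(C)C)(C(C)C)C(C)C)C[C@@H](O[Si](C)(C)C(C)(C)C)[C@H](CC)C(=O)O[C@H](C)[C@H](C)/C=C/C=C/C=C/C=C/[Sn](CCCC)(CCCC)CCCC | intermediate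
48 | 3,9,11,13,15-penta-O-TBS-5-O-TIPS macrolactone (28-membered ring, all-E pentaene) | CC[C@@H]1C(=O)O[C@H](C)[C@H](C)/C=C/C=C/C=C/C=C/C=C/[C@@H](O[Si](C)(C)C(C)(C)C)[C@H](C)[C@H](O[Si](C)(C)C(C)(C)C)C[C@@H](O[Si](C)(C)C(C)(C)C)C[C@@H](O[Si](C)(C)C(C)(C)C)CCC[C@H](O[Si](C(C)C)(C(C)C)C(C)C)C[C@H]1O[Si](C)(C)C(C)(C)C | intermediate
49 | (3S,4R,6S,10S,12S,14R,15R,16R,17E,19E,21E,23E,25E,27R,28R)-3-ethyl-4,6,10,12,14,16-hexahydroxy-15,27,28-trimethyl-1-oxacyclooctacosa-17,19,21,23,25-pentaen-2-one | CC[C@@H]1C(=O)O[C@H](C)[C@H](C)/C=C/C=C/C=C/C=C/C=C/[C@@H](O)[C@H](C)[C@H](O)C[C@@H](O)C[C@@H](O)CCC[C@H](O)C[C@H]1O | target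

**Step count**

- Total step count: 31.
- Longest linear sequence: 18 steps (steps 1–4, 10–20 and 29–31). The branch through steps 5–8 is equally long.

**The three steps most likely to fail**

Step 15 (carbonylation). Cobaltate attack may spread over both oxirane carbons because the two arms differ only beyond their first CH2. The crowded trans-oxirane may also be activated so slowly that rearrangement competes. The fallback builds the same C1–C3 unit by auxiliary-controlled aldol chemistry and sets out from alkene 24.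
- Lemieux–Johnson cleavage (K2OsO4·2H2O cat., NaIO4, 2,6-lutidine, dioxane–H2O) gives the C3 aldehyde F1.
- An Evans syn aldol with the dibutylboron enolate of (S)-4-benzyl-3-butanoyl-1,3-oxazolidin-2-one (Bu2BOTf, Et3N, CH2Cl2, −78 °C) gives the (2S,3R) aldol imide F2.
- LiOH/H2O2 removes the auxiliary to give the benzyl-protected hydroxy acid F3.
- Carboxyl-activating lactonisation (PhSO2Cl, pyridine, 0 °C, retention at C3) returns to the route at β-lactone 27.

Step 30 (Stille ring closure). Oligomerisation may outrun ring closure, and the tetraenylstannane may lose tin or isomerise during the long high-dilution run. The fallback swaps the order of the two bond formations and sets out from acid 33 and carbinol 45.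
- An intermolecular Stille coupling at normal concentration (Pd2(dba)3·CHCl3, AsPh3, i-Pr2NEt, DMF, dark) gives the pentaene seco acid F4.
- Shiina macrolactonisation (2-methyl-6-nitrobenzoic anhydride, DMAP, toluene, slow addition) closes the C1–O27 bond and returns to the route at macrolactone 48.

Step 10 (relay coupling). After the Brook shift the second alkylation on the α-branched oxirane 14 may be too slow. The relayed anion would then be quenched and the sequence would stop after one epoxide. The fallback joins the halves by an aldol reaction at C12–C13 and sets out from alkene 12 and epoxide 8.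
- Ozonolysis of 12 (O3, CH2Cl2, −78 °C; PPh3) gives the C13 aldehyde F5.
- Epoxide 8 is opened with 2-lithio-2-methyl-1,3-dithiane to give the C9 carbinol F6.
- F6 is silylated (TBSOTf, 2,6-lutidine) to the TBS ether F7 and unmasked (MeI, CaCO3, aq. MeCN) to the methyl ketone F8.
- A reagent-controlled boron aldol follows, using Et3N and the Ipc2BCl enantiomer that favours the 13R carbinol. Reaction of the enolate of F8 with F5 returns to the route at hydroxy ketone 22.

**Further compounds**

F1 | step 15 | C3 aldehyde (C3–C16, protected as in 24) | c1ccccc1COC[C@@H](O[Si](C)(C)C(C)(C)C)[C@H](C)[C@H](O[Si](C)(C)C(C)(C)C)C[C@@H](O[Si](C)(C)C(C)(C)C)C[C@@H](O[Si](C)(C)C(C)(C)C)CCC[C@H](O[Si](C(C)C)(C(C)C)C(C)C)CC=O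
F2 | step 15 | (2S,3R) aldol imide with the (S)-4-benzyloxazolidinone auxiliary | c1ccccc1COC[C@@H](O[Si](C)(C)C(C)(C)C)[C@H](C)[C@H](O[Si](C)(C)C(C)(C)C)C[C@@H](O[Si](C)(C)C(C)(C)C)C[C@@H](O[Si](C)(C)C(C)(C)C)CCC[C@H](O[Si](C(C)C)(C(C)C)C(C)C)C[C@@H](O)[C@H](CC)C(=O)N1[C@@H](Cc2ccccc2)COC1=O
F3 | step 15 | benzyl-protected (2S,3R)-3-hydroxy acid | c1ccccc1COC[C@@H](O[Si](C)(C)C(C)(C)C)[C@H](C)[C@H](O[Si](C)(C)C(C)(C)C)C[C@@H](O[Si](C)(C)C(C)(C)C)C[C@@H](O[Si](C)(C)C(C)(C)C)CCC[C@H](O[Si](C(C)C)(C(C)C)C(C)C)C[C@@H](O)[C@H](CC)C(=O)O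
F4 | step 30 | pentaene seco acid (27-OH and C1 acid free) | C[C@@H](O)[C@H](C)/C=C/C=C/C=C/C=C/C=C/[C@@H](O[Si](C)(C)C(C)(C)C)[C@H](C)[C@H](O[Si](C)(C)C(C)(C)C)C[C@@H](O[Si](C)(C)C(C)(C)C)C[C@@H](O[Si](C)(C)C(C)(C)C)CCC[C@H](O[Si](C(C)C)(C(C)C)C(C)C)C[C@@H](O[Si](C)(C)C(C)(C)C)[C@H](CC)C(=O)O
F5 | step 10 | C13 aldehyde, 4-(benzyloxy)-3-(tert-butyldimethylsilyloxy)-2-methylbutanal (14,15-syn) | c1ccccc1COC[C@@H](O[Si](C)(C)C(C)(C)C)[C@H](C)C=O
F6 | step 10 | C9 carbinol with a 2-methyl-1,3-dithiane at C11 | CC1(SCCCS1)C[C@@H](O)CCC[C@H](O[Si](C(C)C)(C(C)C)C(C)C)C/C=C/CC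
F7 | step 10 | O9-TBS ether of F6 | CC1(SCCCS1)C[C@@H](O[Si](C)(C)C(C)(C)C)CCC[C@H](O[Si](C(C)C)(C(C)C)C(C)C)C/C=C/CC
F8 | step 10 | C2–C12 methyl ketone (C11 carbonyl) | CC(=O)C[C@@H](O[Si](C)(C)C(C)(C)C)CCC[C@H](O[Si](C(C)C)(C(C)C)C(C)C)C/C=C/CC
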